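**Two channels.** The target and the isomer of the product, we assume, start from different charged species: the target from the starting material, the isomer from the other conformer. The new flask, at 1.0 M with 0.250 equiv of other conformer, follows two earlier runs.

| flask | starting material | other conformer | remark | time |
|---|---|---|---|---|
| red | 0.50 M | 0.25 equiv | run made earlier |  |
| blue | 0.75 M | 0.25 equiv | run made earlier |  |
| flask | 1.0 M | 0.250 equiv |  | 2.5 h |

| run | time / h | target / % | isomer of the product / % | starting material / % |
|---|---|---|---|---|
| red | 0.133 | 3 | 2 | 83 |
| red | 0.417 | 10 | 3 | 68 |
| red | 0.667 | 16 | 9 | 64 |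
| red | 1.00 | 20 | 13 | 52 |
| red | 1.50 | 24 | 12 | 35 |
| red | 2.00 | 30 | 15 | 27 |
| red | 2.50 | 30 | 21 | 22 |
| blue | 0.133 | 3 | 1 | 81 |
| blue | 0.417 | 11 | 4 | 70 |
| blue | 0.667 | 17 | 7 | 61 |
| blue | 1.00 | 21 | 10 | 53 |
| blue | 1.50 | 28 | 14 | 37 |
| blue | 2.00 | 24 | 13 | 27 |
| blue | 2.50 | 29 | 19 | 21 |

(each reading ± 2 percentage points)

- share of target in target plus isomer of the product at 2.0 min
- share of target in target plus isomer of the product at 15 min
- share of target in target plus isomer of the product at 2.5 h
- which of target and isomer of the product there is more of at 2.5 h

- what was read earlier has a scatter of 2 percentage points, one standard deviation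

**Main step.** With starting material going to target as the sole step, no isomer forms and the target's share stands at 100%.

**Second channel.** Adding the route from the other conformer brings in one number, the opening ratio, isomer formed per target formed at the start of a run: 0.500 on the pooled first readings of red and blue, taken at 0.133 h. Its inverse is the early selectivity factor. The early share is then one over one plus the ratio, 66.7%. If both channels are first order, then at one temperature the opening ratio ignores concentration and scales with the equivalents of other conformer. The new flask has the equivalents of red and blue, so we take 66.7% for 2.0 min. This is a poor reading: the isomer stands at 2% in red and 1% in blue, with a scatter of 2 percentage points.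

**Later steps.** The pooled share reads 75.0% at 0.417 h and 59.6% at 2.50 h. We read this as a crossing: the opening channel fades, then some later loss of target pulls the share down. Our reckoning for 15 min is the midpoint of the first two shares, 70.8%, and for 2.5 h it is 59.6%, with target ahead.

**The forecast.** It gave 71% at 2.0 min, 70% at 15 min and 62% at 2.5 h, with target ahead, and called the earliest value “pure extrapolation because almost no product exists yet”. Our early figure stands below its figure.

**The flask.** The flask gives 59.6% at 2.0 min, 65.7% at 15 min and 58.7% at 2.5 h, with target ahead.

    other conformer → isomer of the product (k = 0.0180 min⁻¹)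
    target → over-reaction product (k = 5.30 × 10⁻⁶ min⁻¹)
    starting material + target → side product (k = 0.0120 M⁻¹ min⁻¹)
    target ⇌ isomer of the product (K = 1.40, k = 0.00140 min⁻¹)
    starting material ⇌ dormant form (K = 2.90, k = 0.00110 min⁻¹)
    starting material ⇌ other conformer (K = 0.120, k = 0.0180 min⁻¹)
    starting material → target (k = 0.00610 min⁻¹)

The other conformer has a half-life of 0.64 h by its loss to isomer alone. The flask's share at 2.0 min makes the ratio 0.677; our 0.500 was read in red and blue at 0.133 h. Scaled to the neighbour charged with 0.620 equiv of other conformer, it becomes 1.68, a share of 37.3%; that neighbour gives 39.5% at 2.0 min.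

The numbers in the tables come from a simulation on assumed constants; noise was put on by code.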